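East and north-west are neighbours of this flask, each with one constant doubled, so I want the quantity that feels both constants.

    gas phase ⇌ dissolved gas, rate k1*(csat - [dissolved gas]) (k1 = 0.66 /s, csat = 0.24 mM)
    starting material + dissolved gas → target (k2 = 250 /M/s)
    target ⇌ isomer of the product (K3 = 1.8, k3 = 0.047 /s)
    dissolved gas → decomposed reagent (k4 = 1.1 /s)
    starting material ⇌ dormant form (K5 = 30, k5 = 0.011 /s)

starting material 1.0 mM; gas phase 0.24 mM (held); time 20 s

- at the start none of the gas is dissolved
- run time (flask): 20 s

* how much target there is at 20 s, in percent of the starting material charged
* concentration of dissolved gas in solution at 5.0 s, in percent of saturation
* the change that raises the amount of target at 20 s, in percent of the starting material charged most ("none" if none brings more than 2 percentage points) (east / north-west / none)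
* amount of target at 20 s, in percent of the starting material charged, after north-west

I build the flask up one process at a time, with A for starting material, B for dissolved gas, kT for the transfer coefficient, kD for the decomposition constant and kR for the rate constant of the main step. With transfer and the main step and no other, B stops rising at a share kT/(kT+kR·A) of saturation, which at the charged A is 72.5%. Adding decomposition lowers this share further, since 1.1 /s is larger than the 0.250 /s of the main step. The level where B is made as fast as it is used becomes the plateau share φ = kT/(kT+kD+kR·A), here 32.8%. B relaxes to it with a half-life of 0.345 s, far shorter than the 20 s of the run, so I freeze B at 0.0788 mM and expect about that share at 5.0 s.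

A is then consumed in a pseudo-first-order way at 0.0197 /s, which by the main step with nothing else would make 32.6% of target. Adding the forward rate to the dormant form makes A fall at 0.0307 /s and cuts this to 29.4%. Adding the isomer, whose exchange with target relaxes at 0.0731 /s, leaves me 19.8% of target. Doubling saturation doubles the plateau, whereas doubling kT raises φ to 49.4%, a factor of 1.51, which is less than a doubling, so I choose east.

The forecast gives 19.7% of target, 33.4% of saturation, east as the best change and 26.9% after north-west, on the ground that “Doubling saturation doubles the dissolved gas level, whereas doubling the transfer coefficient raises it only about 1.5-fold”. My own figures differ a little, 19.8% of target and 32.8% of saturation, and I have reckoned no amount of target after north-west.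

The simulation gives 20.0% of target at 20 s and 33.3% of saturation at 5.0 s. East is best, with a gain of 13 percentage points against 7.3 points for north-west, which ends at 27.3%.

The plateau share, recomputed with the A that stands in the flask left until 80.0 s and multiplied by saturation, gives 0.0890 mM of dissolved gas, and that flask holds 0.0890 mM. The flask at 20 s is far from rest, though, with 54.0% of the starting material left. By 200 s that falls to 0.500%, target creeps up to 23.8%, the isomer reaches 42.5% and the dormant form 33.2%. Dissolved gas stands at 0.0899 mM, and decomposed reagent climbs from 1.74 mM to 19.3 mM.

Its constants belong to no real substance; the result is computed.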